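The north-east run is the south-west charge with 100 mM of Prd added at the start, so the gap between the two runs can be read as the response to a step.

| flask | Sub | Rgt | Prd | time |
|---|---|---|---|---|
| south-west | 200 mM | 600 mM |  |  |
| south | 120 mM | 520 mM |  |  |
| west | 200 mM | 1800 mM |  |  |
| north-east | 200 mM | 600 mM | 100 mM |  |
| north-west | 200 mM | 600 mM |  | 99 min |

| run | time / min | [Prd] / mM |
|---|---|---|
| south-west run | 5.5 | 38.1 |
| south-west run | 11 | 66.0 |
| south-west run | 16 | 83.4 |
| south-west run | 22 | 96.7 |
| south-west run | 28 | 107.6 |
| south-west run | 33 | 111.2 |
| south run | 5.5 | 21.9 |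
| south run | 11 | 37.7 |
| south run | 16 | 50.1 |
| south run | 22 | 58.8 |
| south run | 28 | 62.9 |
| south run | 33 | 66.1 |
| west run | 5.5 | 46.6 |
| west run | 11 | 79.7 |
| west run | 16 | 100.6 |
| west run | 22 | 115.0 |
| west run | 28 | 122.9 |
| west run | 33 | 125.3 |
| north-east run | 5.5 | 130.0 |
| north-east run | 11 | 151.5 |
| north-east run | 16 | 163.9 |
| north-east run | 22 | 172.6 |
| north-east run | 28 | 176.3 |
| north-east run | 33 | 176.2 |

(scatter of a reading: 0.6 mM)

- Overall: Sub + Rgt -> Prd.
- Constant volume, constant temperature.
- A reading of a species includes what of it is bound.
- "The second partner" is Rgt.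
- An order is taken over about fifteen percent of the charge, up and down.

* the exponent of [Sub] in the starting rate at the charge of the south-west run (at the point where two percent of the Sub have become Prd) (one fixed amount of Prd, the same in the runs compared)
* the exponent of [Rgt] in the starting rate at the charge of the south-west run (at the point where two percent of the Sub have become Prd)
* Prd in the north-west run at 99 min, as a share of the Sub charged

Here is my own reckoning. If added Prd leaves the making of Prd untouched and Prd is lost in proportion to what is present, the gap falls from 100 mM as a plain exponential. At 33 min the gap reads 65.0 mM, so τ comes to 76.6 min, where τ is the loss time constant, the time in which Prd left to itself falls by a factor e.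

The objection is that a reverse step or a slowed forward step could also narrow the gap, and τ might then drift with time. At 16 min the gap reads 80.5 mM, which gives 73.8 min. The two values differ by 2.80 min, less than the 3.58 min of scatter on that early value, so I keep one τ.

For the making side, the north-west flask has 600 mM of Rgt against 200 mM of Sub, so I treat Sub as pseudo-first-order with a rate constant a. The first south-west reading, 38.1 mM at 5.5 min, plus the Prd lost meanwhile, gives a = 0.0400 min⁻¹. With b the inverse of τ, two first-order lags in series leave a share a/(a−b) times (e^(−bt) − e^(−at)) of the Sub charged as Prd, which at 99 min is 37.9%.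

But a may drift as Rgt is used. The same formula gives 113.6 mM for the south-west run at 33 min, more than the reading of 111.2 mM. Lowering a to 0.0360 min⁻¹ moves the north-west figure to 38.6%, so I stay with my estimate.

The forecast gives 58.5%, with exponents 0.97 for Sub and 0.3 for Rgt, and holds that “the catalyst is probably dying, perhaps alongside reversibility”. It expects a stall and I expect a decline, 21 percentage points lower.

The flask gives 37.9% at 99 min, with exponents 0.94 for Sub and 0.41 for Rgt. The loss of Prd to X moves the readings by 44 in units of the scatter, root mean square.

    Sub + Rgt → Prd + Byp (0.2436 M⁻¹ min⁻¹)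
    Sub + Rgt ⇌ Sub.Rgt, settled at all times (4.060 M⁻¹)
    Prd → X (0.01314 min⁻¹)

Now take τ to the west run. Its first reading, 46.6 mM, gives a = 0.0502 min⁻¹, and with τ unchanged the series formula puts Prd at 124.1 mM at 33 min, where the reading is 125.3 mM.

The readings are simulated with constants of no real substance, and the scatter is random.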